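**Strategy.** Ring B of the target, the 2-acetyl-3,5-dihydroxy-4,4-dimethylcyclohexa-2,5-dienone, is cut into an isobutyrate unit (the gem-dimethyl carbon C-4 with the oxygenated carbon C-5) and an acetoacetyl unit (C-3, C-2, C-1, C-6). In the key step the lithium enolate of methyl isobutyrate and diketene are joined in one pot: C-acylation forms C-3–C-4, and Dieckmann closure of the derived dianion forms C-5–C-6, giving filicinic acid. The step exploits the 1,3,5-trioxygenation of ring B and its quaternary C-4, which is flanked by two carbonyl carbons and cannot enolise. The precursors are two commodity chemicals; C-acetylation at C-2 and a Mannich-directed methylene coupling at C-6 with butanoylphloroglucinol (ring A) complete the route.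

Key step: step 1

Remark on the chemistry (assumption): the β-triketone rings are written as the dienol tautomer of the target SMILES; filicinic acid 5 has a mirror plane through C-1 and C-4, so its two ring CH carbons are equivalent, and the one acetylated in step 2 is by definition C-2, the other C-6.

Step 1
Reactants: 1 methyl isobutyrate; 2 diketene
Product: 5 filicinic acid (3,5-dihydroxy-4,4-dimethylcyclohexa-2,5-dien-1-one), via lithium enolate of methyl isobutyrate 3 (not isolated), via lithium enolate of methyl 2,2-dimethyl-3,5-dioxohexanoate 4 (not isolated)
Conditions: LiN(i-Pr)2 (1.05 equiv), THF, −78 °C; 2 (1.0 equiv), −78 °C; then LiN(i-Pr)2 (1.2 equiv), −78 °C → rt; aq. HCl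
Reagents that add atoms: none
Why: Enolate 3 should attack the strained lactone carbonyl of diketene through carbon (Claisen-type C-acylation with acyl–oxygen cleavage), which forms the C-3–C-4 bond and gives the chelated β-diketonate 4; the second portion of base then removes a proton from the terminal methyl group, the only enolisable position left, and the dianion closes onto the ester carbonyl (Dieckmann condensation), which forms the C-5–C-6 bond and expels methoxide. The closest known reaction types are the acetoacetylation of carbanions by diketene and the Claisen cyclisation of β-diketone dianions onto esters. The six-membered ring closes in a 6-(enolendo)-exo-trig mode, helped by the gem-dimethyl effect. No stereocentre is formed. The step needs C- over O-acylation in both stages: a lithium ester enolate in THF acylates on carbon, and any enol lactone from O-cyclisation should be reopened by the LiOMe set free and funnelled to the trione, which leaves the equilibrium as its stable enolate. The quaternary C-4 rules out proton transfer back to the isobutyrate carbon and any alternative dianion.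

Step 2
Reactants: 5 filicinic acid
Product: 6 2-acetylfilicinic acid (2-acetyl-3,5-dihydroxy-4,4-dimethylcyclohexa-2,5-dien-1-one)
Conditions: AcCl (1.1 equiv), AlCl3 (3 equiv), PhNO2, rt → 60 °C; ice/aq. HCl
Reagents that add atoms: acetyl chloride, CC(Cl)=O
Why: Friedel–Crafts-type C-acylation of the enolised cyclic β-triketone (O-acylation followed by an AlCl3-mediated Fries-type O→C shift), where the mirror symmetry of 5 allows only one mono-acetyl product and the aluminium chelate of 6 resists a second acylation.

Step 3
Reactants: 7 phloroglucinol; 8 butanoyl chloride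
Product: 9 1-(2,4,6-trihydroxyphenyl)butan-1-one (butanoylphloroglucinol)
Conditions: AlCl3 (3 equiv), PhNO2/CH2Cl2, 0 °C → 45 °C; ice/aq. HCl
Reagents that add atoms: none
Why: Friedel–Crafts acylation of the threefold-symmetric phloroglucinol, which should stop after one acyl group because the AlCl3-complexed aryl ketone is deactivated.

Step 4
Reactants: 6 2-acetylfilicinic acid; 9 1-(2,4,6-trihydroxyphenyl)butan-1-one
Product: 12 target 2-acetyl-6-[(3-butanoyl-2,4,6-trihydroxyphenyl)methyl]-3,5-dihydroxy-4,4-dimethylcyclohexa-2,5-dien-1-one, via Mannich base 10 (not isolated), via methylidene triketone 11 (not isolated)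
Conditions: CH2=NMe2+ I− (1.0 equiv), NaOAc (1.0 equiv), MeCN, rt; then 9 (3 equiv), 70 °C; aq. HCl
Reagents that add atoms: N,N-dimethylmethyleneiminium iodide, C=[N+](C)C.[I-]
Why: A Mannich reaction at C-6, the only free ring CH of 6, should give betaine 10, which on warming loses dimethylamine (retro-Michael, E1cB) to the 6-methylidene triketone 11, and this quinone-methide-like acceptor is captured by a free nuclear carbon of 9 in a Friedel–Crafts-type Michael addition; full conversion of 6 into 10 beforehand suppresses the symmetric dimer and the excess of 9 suppresses double alkylation.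

**Compound list**

1 | methyl isobutyrate (methyl 2-methylpropanoate) | COC(=O)C(C)C | starting material
2 | diketene (4-methylideneoxetan-2-one) | C=C1CC(=O)O1 | starting material
3 | lithium enolate of methyl isobutyrate | COC(O[Li])=C(C)C | intermediate
4 | lithium enolate of methyl 2,2-dimethyl-3,5-dioxohexanoate (Z, chelated) | COC(=O)C(C)(C)C(=O)/C=C(/C)O[Li] | intermediate
5 | filicinic acid (3,5-dihydroxy-4,4-dimethylcyclohexa-2,5-dien-1-one) | CC1(C)C(O)=CC(=O)C=C1O | intermediate
6 | 2-acetylfilicinic acid (2-acetyl-3,5-dihydroxy-4,4-dimethylcyclohexa-2,5-dien-1-one) | CC(=O)C1=C(O)C(C)(C)C(O)=CC1=O | intermediate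
7 | phloroglucinol (benzene-1,3,5-triol) | Oc1cc(O)cc(O)c1 | starting material
8 | butanoyl chloride | CCCC(Cl)=O | starting material
9 | 1-(2,4,6-trihydroxyphenyl)butan-1-one | CCCC(=O)c1c(O)cc(O)cc1O | intermediate
10 | Mannich base, 2-acetyl-6-[(dimethylamino)methyl]-3,5-dihydroxy-4,4-dimethylcyclohexa-2,5-dien-1-one | CN(C)CC1=C(O)C(C)(C)C(O)=C(C(C)=O)C1=O | intermediate
11 | methylidene triketone, 2-acetyl-3-hydroxy-4,4-dimethyl-6-methylidenecyclohex-2-ene-1,5-dione | C=C1C(=O)C(C)(C)C(O)=C(C(C)=O)C1=O | intermediate
12 | 2-acetyl-6-[(3-butanoyl-2,4,6-trihydroxyphenyl)methyl]-3,5-dihydroxy-4,4-dimethylcyclohexa-2,5-dien-1-one | CCCC(=O)c1c(O)cc(O)c(CC2=C(O)C(C)(C)C(O)=C(C(C)=O)C2=O)c1O | target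

**Totals.** Total step count: 4. Longest linear sequence: 3 steps (steps 1, 2 and 4); step 3 is a one-step side branch.

**Steps most likely to fail**

1. Step 1 (key step). The ester enolate may deprotonate diketene and start its anionic oligomerisation instead of opening the lactone, and the ring closure may stall at the enol lactone from O-attack. The fallback sets out from 1 and comes back at 5, making the same two ring bonds in separate, individually known operations. Compound 1 is silylated (LiN(i-Pr)2, Me3SiCl, THF, −78 °C) to 1-methoxy-2-methyl-1-(trimethylsilyloxy)prop-1-ene F1. Heating F1 with 2,2,6-trimethyl-4H-1,3-dioxin-4-one in toluene at 110 °C releases acetylketene by retro-[4+2] loss of acetone; the ketene acetal should capture it in a hetero-Diels–Alder reaction to give 2-methoxy-3,3,6-trimethyl-2-(trimethylsilyloxy)-2,3-dihydro-4H-pyran-4-one F2, which forms C-3–C-4. Methanolysis opens F2 to methyl 2,2-dimethyl-3,5-dioxohexanoate F3. The isolated diketo ester is then closed as its dianion (LiN(i-Pr)2, 2.2 equiv, THF, −78 °C → rt), which forms C-5–C-6 and gives 5.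

2. Step 4. The product keeps one free nuclear position and may be alkylated a second time, and under the warm buffered conditions the methylene bridge may transfer reversibly, scrambling the material toward the symmetric dimers. The fallback sets out from 6 and comes back at 12. Compound 6 is condensed with aqueous formaldehyde (0.5 equiv, dilute aq. NaOH, rt) to the symmetric dimer albaspidin AA F4. F4 is then equilibrated with an excess of 9 in dilute aqueous Na2CO3 at rt; retro-Michael fragmentation of F4 releases 11, which 9 should trap to give 12, while the liberated 6 is recovered and recycled.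

3. Step 2. The acylation may stop at the enol ester, run on to the diacetyl compound, or be reversed by Lewis-acid-mediated deacylation on prolonged heating. The fallback sets out from 5 and comes back at 6. Compound 5 is O-acetylated (Ac2O, 1.0 equiv, Et3N, CH2Cl2, 0 °C) to the enol acetate 3-acetoxy-5-hydroxy-4,4-dimethylcyclohexa-2,5-dien-1-one F5. F5 is then rearranged to 6 by nucleophile-catalysed O→C acyl migration (4-(dimethylamino)pyridine, cat., MeCN, rt).

**Further compounds**

F1 | step 1 | 1-methoxy-2-methyl-1-(trimethylsilyloxy)prop-1-ene | COC(O[Si](C)(C)C)=C(C)C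
F2 | step 1 | 2-methoxy-3,3,6-trimethyl-2-(trimethylsilyloxy)-2,3-dihydro-4H-pyran-4-one | COC1(O[Si](C)(C)C)OC(C)=CC(=O)C1(C)C
F3 | step 1 | methyl 2,2-dimethyl-3,5-dioxohexanoate | COC(=O)C(C)(C)C(=O)CC(C)=O
F4 | step 4 | albaspidin AA, 2,2'-methylenebis(6-acetyl-3,5-dihydroxy-4,4-dimethylcyclohexa-2,5-dien-1-one) | CC(=O)C1=C(O)C(C)(C)C(O)=C(CC2=C(O)C(C)(C)C(O)=C(C(C)=O)C2=O)C1=O
F5 | step 2 | 3-acetoxy-5-hydroxy-4,4-dimethylcyclohexa-2,5-dien-1-one | CC(=O)OC1=CC(=O)C=C(O)C1(C)C
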